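**Retrosynthetic overview**
- No ring is formed at any stage: both benzene rings are bought intact, so there is no ring-forming order.
- Last disconnection: a temporary phenolic palmitate (aryl ester C–O), removed selectively beside the benzylic palmitate and the methyl ester.
- Key disconnection: the diaryl ether C–O bond, made by direct C–H aryloxylation of the ring-A arene (para to its OMe, between the two acyloxy-bearing substituents) with symmetric methyl 2,6-dihydroxy-4-methylbenzoate via a transient diaryl-λ3-iodane.
- First disconnection: both palmitoyl C–O bonds, made in one double acylation of 3-(hydroxymethyl)-5-methoxyphenol.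

Assumption: the target has no stereocentre and its diaryl ether axis rotates freely, so it is achiral and is made as the single compound drawn; 3-(hydroxymethyl)-5-methoxyphenol and methyl 2,6-dihydroxy-4-methylbenzoate are taken as catalogue building blocks.

**Step 1**
Reactants: 1 3-(hydroxymethyl)-5-methoxyphenol; 2 hexadecanoyl chloride (palmitoyl chloride, 2.2 equiv)
Product: 3 3-[(hexadecanoyloxy)methyl]-5-methoxyphenyl hexadecanoate
Conditions: Et3N, DMAP (cat.), CH2Cl2, 0 °C to rt
Reagents that add atoms: none
Why: DMAP-catalysed O-acylation with an acid chloride (nucleophilic acyl substitution) esterifies both the benzylic alcohol and the phenol, installing the final palmitate and a phenolic palmitate that blocks the phenol, leaves OMe as the only strong para director and is later removable without touching an alkyl ester; no stereocentre is formed.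

**Step 2**
Reactants: 3 3-[(hexadecanoyloxy)methyl]-5-methoxyphenyl hexadecanoate; 4 methyl 2,6-dihydroxy-4-methylbenzoate (1.5 equiv)
Product: 6 methyl 2-{2-(hexadecanoyloxy)-6-[(hexadecanoyloxy)methyl]-4-methoxyphenoxy}-6-hydroxy-4-methylbenzoate, via aryl(4-methoxyphenyl)iodonium tosylate 5 (not isolated)
Conditions: 4-iodoanisole, mCPBA, TsOH·H2O, CH2Cl2/TFE (3:1), rt; evaporate; then 4, t-BuOK, THF, 0 °C to rt
Reagents that add atoms: none
Why: Proposed new method: a one-pot dehydrogenative C–H/O–H coupling in which [hydroxy(tosyloxy)iodo]-4-methoxybenzene, made in the flask, attacks 3 by electrophilic aromatic substitution at the only C–H para to OMe (the acyloxy group is a much weaker director and all three free positions are equally flanked, so electronics decide) to give iodonium salt 5, whose tosylate is exchanged at iodine for the mono-phenoxide of symmetric 4, after which the T-shaped Ar2I–OAr intermediate collapses by ligand coupling (SNAr-like reductive elimination) that transfers the di-ortho-substituted, inductively more electron-poor ring A in preference to the 4-methoxyphenyl spectator; the closest known reaction types are the Koser-type condensation of arenes with aryl-λ3-iodanes in fluoroalcohols and the metal-free O-arylation of phenoxides with diaryliodonium salts, which have not been merged into a site-selective C–H aryloxylation at a flanked position of an acyloxy-anisole to give a tri-ortho-substituted diaryl ether, and no stereocentre is formed.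

**Step 3**
Reactants: 6 methyl 2-{2-(hexadecanoyloxy)-6-[(hexadecanoyloxy)methyl]-4-methoxyphenoxy}-6-hydroxy-4-methylbenzoate
Product: 7 betaethrin E = methyl 2-{2-hydroxy-6-[(hexadecanoyloxy)methyl]-4-methoxyphenoxy}-6-hydroxy-4-methylbenzoate
Conditions: pyrrolidine (3 equiv), THF, 0 °C to rt
Reagents that add atoms: none
Why: Chemoselective aminolysis of an aryl ester: the phenolic palmitate (phenoxide leaving group) acylates a secondary amine at room temperature, whereas the primary benzylic palmitate and the hindered, hydrogen-bonded 2,6-disubstituted methyl benzoate need heating for aminolysis; no stereocentre is involved.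

**Compound list**
1 | 3-(hydroxymethyl)-5-methoxyphenol | OCc1cc(OC)cc(O)c1 | starting material
2 | hexadecanoyl chloride (palmitoyl chloride) | CCCCCCCCCCCCCCCC(=O)Cl | starting material
3 | 3-[(hexadecanoyloxy)methyl]-5-methoxyphenyl hexadecanoate | CCCCCCCCCCCCCCCC(=O)OCc1cc(OC)cc(OC(=O)CCCCCCCCCCCCCCC)c1 | intermediate
4 | methyl 2,6-dihydroxy-4-methylbenzoate | COC(=O)c1c(O)cc(C)cc1O | starting material
5 | {2-(hexadecanoyloxy)-6-[(hexadecanoyloxy)methyl]-4-methoxyphenyl}(4-methoxyphenyl)iodonium 4-methylbenzenesulfonate | CCCCCCCCCCCCCCCC(=O)OCc1cc(OC)cc(OC(=O)CCCCCCCCCCCCCCC)c1[I+]c1ccc(OC)cc1.[O-]S(=O)(=O)c1ccc(C)cc1 | intermediate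
6 | methyl 2-{2-(hexadecanoyloxy)-6-[(hexadecanoyloxy)methyl]-4-methoxyphenoxy}-6-hydroxy-4-methylbenzoate | CCCCCCCCCCCCCCCC(=O)OCc1cc(OC)cc(OC(=O)CCCCCCCCCCCCCCC)c1Oc1cc(C)cc(O)c1C(=O)OC | intermediate
7 | betaethrin E, methyl 2-{2-hydroxy-6-[(hexadecanoyloxy)methyl]-4-methoxyphenoxy}-6-hydroxy-4-methylbenzoate (achiral) | CCCCCCCCCCCCCCCC(=O)OCc1cc(OC)cc(O)c1Oc1cc(C)cc(O)c1C(=O)OC | target

**Totals**
Total step count: 3. Longest linear sequence: 3 steps (1 → 3 → 6 → 7).

**Steps most likely to fail, with fallbacks**

Step 2 (proposed new step) is the most likely to fail. The risks are slow or mis-sited iodane attack at the flanked C–H, partial transfer of the 4-methoxyphenyl group instead of ring A, and acyl transfer from the iodonium-activated aryl palmitate to the phenoxide. The fallback uses known chemistry, sets out from 3 and comes back at 6. Compound 3 is iodinated para to OMe with NIS and catalytic TFA in MeCN/CH2Cl2 to give 2-iodo-5-methoxy-3-[(hexadecanoyloxy)methyl]phenyl hexadecanoate F1. This is oxidised with mCPBA/TsOH·H2O and captured with 1,3,5-trimethoxybenzene to give the isolable salt {2-(hexadecanoyloxy)-6-[(hexadecanoyloxy)methyl]-4-methoxyphenyl}(2,4,6-trimethoxyphenyl)iodonium 4-methylbenzenesulfonate F2. The trimethoxyphenyl group in F2 is a reliable non-transferred spectator. Metal-free O-arylation of the potassium mono-phenoxide of 4 with F2 (t-BuOK, THF, rt) then gives 6.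

Step 3 is the second risk. The ortho-aryloxy-hindered phenolic palmitate may cleave slowly, or some benzylic palmitate may be lost. The fallback sets out from 6 and comes back at 7. Both palmitates are removed by methanolysis (K2CO3, MeOH/THF, rt), under which the ring-B methyl ester is unchanged, to give methyl 2-hydroxy-6-[2-hydroxy-6-(hydroxymethyl)-4-methoxyphenoxy]-4-methylbenzoate F3. The primary benzylic alcohol of F3 is then acylated selectively over the two phenols with immobilised Candida antarctica lipase B and vinyl palmitate (MTBE, 40 °C) to give 7.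

Step 1 is the least risky. The phenol may acylate incompletely, or the waxy diester may be hard to purify from palmitic by-products. The fallback sets out from 1 and comes back at 3. Lipase-catalysed acylation (immobilised Candida antarctica lipase B, vinyl palmitate, MTBE, 40 °C) esterifies only the benzylic alcohol to give 3-hydroxy-5-methoxybenzyl hexadecanoate F4. The remaining phenol of F4 is then esterified with palmitic acid by carbodiimide coupling (EDC·HCl, DMAP, CH2Cl2) to give 3.

**Further compounds**
F1 | step 2 | 2-iodo-5-methoxy-3-[(hexadecanoyloxy)methyl]phenyl hexadecanoate | CCCCCCCCCCCCCCCC(=O)OCc1cc(OC)cc(OC(=O)CCCCCCCCCCCCCCC)c1I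
F2 | step 2 | {2-(hexadecanoyloxy)-6-[(hexadecanoyloxy)methyl]-4-methoxyphenyl}(2,4,6-trimethoxyphenyl)iodonium 4-methylbenzenesulfonate | CCCCCCCCCCCCCCCC(=O)OCc1cc(OC)cc(OC(=O)CCCCCCCCCCCCCCC)c1[I+]c1c(OC)cc(OC)cc1OC.[O-]S(=O)(=O)c1ccc(C)cc1
F3 | step 3 | methyl 2-hydroxy-6-[2-hydroxy-6-(hydroxymethyl)-4-methoxyphenoxy]-4-methylbenzoate | COC(=O)c1c(O)cc(C)cc1Oc1c(O)cc(OC)cc1CO
F4 | step 1 | 3-hydroxy-5-methoxybenzyl hexadecanoate | CCCCCCCCCCCCCCCC(=O)OCc1cc(OC)cc(O)c1
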